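The route rests on disconnecting the decalin at C4–C5 and C9–C10. Trans-fused rings A and B, with stereocentres C5, C9 and C10 and the exocyclic C8=C12 alkene, are the chair–chair folding pattern of an (E,E)-farnesyl chain joined through C11 to epoxide carbon C1'. A class-two terpene cyclase should close both rings, set the three stereocentres and place the alkene in one final operation that spares the epoxy ketone. Its substrate, farnesyl epoxyquinol 13, comes from a 4-methoxyphenol whose hydroxyl lies ortho to the farnesyl group: oxidative dearomatization then fixes the ketal at C3', auxiliary-controlled nucleophilic epoxidation sets C1' and C2', and a chelation-controlled reduction sets C3'.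

Key step: step 10

Numbering: drimane numbering for the decalin (C11 = linking CH2, C12 = exocyclic CH2); C1' = epoxide carbon bearing C11, C2' = epoxide CH, C3' = CHOH, C4' = C–CH2OH, C5' = =CH, C6' = C=O. "Farnesyl" = (2E,6E)-3,7,11-trimethyldodeca-2,6,10-trien-1-yl; TBS = tert-butyldimethylsilyl.

Remark: the facial bias of the (2S,4S)-dioxane in step 7 is assigned from a chair model (dioxane leaning over C2', axial methyl covering one face); both diol enantiomers are commercial, so the sense can be switched without changing the route.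

Step 1
Reactants: 1 5-hydroxy-2-methoxybenzaldehyde
Product: 2 3-(hydroxymethyl)-4-methoxyphenol
Conditions: NaBH4, MeOH, 0 °C
Reagents that add atoms: none
Why: Borohydride reduction of an aryl aldehyde gives the benzylic alcohol and leaves the phenol and the aryl ether untouched.

Step 2
Reactants: 2 3-(hydroxymethyl)-4-methoxyphenol
Product: 3 3-{[(tert-butyldimethylsilyl)oxy]methyl}-4-methoxyphenol
Conditions: TBSCl (1.05 equiv), imidazole, CH2Cl2/DMF, 0 °C
Reagents that add atoms: tert-butyldimethylsilyl chloride, CC(C)(C)[Si](C)(C)Cl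
Why: Imidazole-mediated O-silylation should take the more nucleophilic primary benzylic alcohol in preference to the undeprotonated phenol, as is usual for hydroxybenzyl alcohols.

Step 3
Reactants: 3 3-{[(tert-butyldimethylsilyl)oxy]methyl}-4-methoxyphenol
Product: 4 2-bromo-5-{[(tert-butyldimethylsilyl)oxy]methyl}-4-methoxyphenol
Conditions: NBS (1.0 equiv), i-Pr2NH (10 mol %), CH2Cl2, 0 °C
Reagents that add atoms: N-bromosuccinimide, O=C1CCC(=O)N1Br
Why: Amine-catalysed electrophilic aromatic bromination of a phenol goes ortho to the hydroxyl, and with the para position blocked by OMe the ortho site para to the bulky silyloxymethyl group should be taken over the one flanked by it.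

Step 4
Reactants: 4 2-bromo-5-{[(tert-butyldimethylsilyl)oxy]methyl}-4-methoxyphenol; 5 (2E,6E)-farnesyl bromide
Product: 7 5-{[(tert-butyldimethylsilyl)oxy]methyl}-2-farnesyl-4-methoxyphenol, via dilithiated phenoxide 6 (not isolated)
Conditions: n-BuLi (1.0 equiv), then t-BuLi (2.1 equiv), THF, −78 °C; CuBr·SMe2 (0.2 equiv), 5 (1.0 equiv), −78 → 0 °C; aq. NH4Cl
Reagents that add atoms: (2E,6E)-farnesyl bromide (5), CC(C)=CCC/C(C)=C/CC/C(C)=C/CBr
Why: Deprotonation followed by bromine–lithium exchange gives the ortho-lithiated phenoxide, and copper-catalysed allylic substitution at the primary carbon of 5 (SN2, not SN2') forms the aryl–C11 bond with the 2E alkene intact.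

Step 5
Reactants: 7 5-{[(tert-butyldimethylsilyl)oxy]methyl}-2-farnesyl-4-methoxyphenol
Product: 8 5-{[(tert-butyldimethylsilyl)oxy]methyl}-2-farnesyl-4,4-dimethoxycyclohexa-2,5-dien-1-one
Conditions: PhI(OAc)2 (1.1 equiv), MeOH, 0 °C
Reagents that add atoms: methanol, CO
Why: Oxidative dearomatization of a 4-methoxyphenol by the trivalent iodine reagent, with capture by methanol at the para carbon, gives the quinone monoketal whose free carbonyl is the former phenol carbon C6', so the ketal sits at C3' by construction.

Step 6
Reactants: 8 5-{[(tert-butyldimethylsilyl)oxy]methyl}-2-farnesyl-4,4-dimethoxycyclohexa-2,5-dien-1-one; 9 (2S,4S)-pentane-2,4-diol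
Product: 10 (2S,4S)-11-{[(tert-butyldimethylsilyl)oxy]methyl}-8-farnesyl-2,4-dimethyl-1,5-dioxaspiro[5.5]undeca-7,10-dien-9-one
Conditions: 9 (3 equiv), PPTS (0.1 equiv), benzene, 4 Å MS, 50 °C
Reagents that add atoms: (2S,4S)-pentane-2,4-diol (9), C[C@H](O)C[C@H](C)O
Why: Acid-catalysed transketalization, driven by removal of methanol, exchanges the dimethyl ketal for the C2-symmetric dioxane, which creates no new stereocentre at C3'.

Step 7
Reactants: 10 (2S,4S)-11-{[(tert-butyldimethylsilyl)oxy]methyl}-8-farnesyl-2,4-dimethyl-1,5-dioxaspiro[5.5]undeca-7,10-dien-9-one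
Product: 11 (1'S,2'R)-C1'–C2' epoxide of 10 (oxirane across the farnesyl-bearing carbon and the CH next to the ketal)
Conditions: Ph3COOH (2 equiv), KN(SiMe3)2 (0.2 equiv), THF, −35 °C
Reagents that add atoms: triphenylmethyl hydroperoxide, OOC(c1ccccc1)(c1ccccc1)c1ccccc1
Why: In this Weitz–Scheffer epoxidation the peroxide anion should add to C2', the only unsubstituted β-carbon of the dienone (C4' is blocked by CH2OTBS and the farnesyl alkenes are not electrophilic), on the face not covered by the axial methyl of the dioxane chair, and closure onto C1' then gives the (1'S,2'R) epoxide, with any minor diastereomer removed by chromatography.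

Step 8
Reactants: 11 (1'S,2'R)-C1'–C2' epoxide of 10
Product: 12 (1S,6R)-1-farnesyl-4-(hydroxymethyl)-7-oxabicyclo[4.1.0]hept-3-ene-2,5-dione
Conditions: 48% aq. HF, MeCN, 0 °C → rt
Reagents that add atoms: water, O
Why: Aqueous HF should cleave the silyl ether and hydrolyse the ketal (the C3' carbonyl oxygen comes from water) under acidity too weak to open the carbonyl-deactivated epoxide or protonate the trisubstituted alkenes.

Step 9
Reactants: 12 (1S,6R)-1-farnesyl-4-(hydroxymethyl)-7-oxabicyclo[4.1.0]hept-3-ene-2,5-dione
Product: 13 (1S,5S,6S)-1-farnesyl-5-hydroxy-4-(hydroxymethyl)-7-oxabicyclo[4.1.0]hept-3-en-2-one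
Conditions: NaBH4 (0.5 equiv), CeCl3·7H2O (1.2 equiv), MeOH, −78 °C
Reagents that add atoms: none
Why: In this Luche 1,2-reduction trivalent cerium held between the primary hydroxyl and the adjacent C3' carbonyl should activate that carbonyl, C6' is shielded by the quaternary C1' carrying the farnesyl chain, and hydride should enter anti to the C2'–O bond so that the new C3' hydroxyl is cis to the epoxide oxygen (3'S).

Step 10
Reactants: 13 (1S,5S,6S)-1-farnesyl-5-hydroxy-4-(hydroxymethyl)-7-oxabicyclo[4.1.0]hept-3-en-2-one
Product: 14 (1S,5S,6S)-5-hydroxy-4-(hydroxymethyl)-1-{[(1S,4aS,8aS)-5,5,8a-trimethyl-2-methylidenedecahydronaphthalen-1-yl]methyl}-7-oxabicyclo[4.1.0]hept-3-en-2-one (target)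
Conditions: recombinant membrane cyclase (microsomes of an Aspergillus oryzae expression host) picked from a panel to give the (5S,9S,10S) decalin, 50 mM potassium phosphate pH 7.5, 2% DMSO, 30 °C, 16 h; EtOAc extraction, SiO2
Reagents that add atoms: none
Why: An active-site acid protonates C3 of the terminal C3=C4 alkene, the C5=C10 alkene adds to the C4 cation (6-endo, ring A, bond C4–C5), the C8=C9 alkene adds to the C10 cation (6-endo, ring B, bond C9–C10), and the C8 cation is quenched by loss of a C12 proton to leave the exocyclic alkene. The closest known reaction type is the protonation-initiated class-two terpene cyclization that this enzyme family carries out on farnesylated epoxycyclohexenones in the biosynthesis of this meroterpenoid class. The trans ring fusion (C5, C10) and the equatorial C11 at C9 follow from anti addition across the two E alkenes in a chair–chair fold, and the absolute sense (5S, 9S, 10S) is set by the enantioface of the fold that the active site enforces, not by the remote C1'–C3' centres. The step needs protonation of the distal alkene only, in the presence of the acid-labile epoxy ketone and allylic alcohol, and deprotonation at C12 rather than C7 or C9; the enzyme pocket, which binds the polar head group far from the catalytic acid and places its base over C12, should secure both, and the (2E,6E) geometry of 13 secures the relative configuration.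

Compound list
1 | 5-hydroxy-2-methoxybenzaldehyde | COc1ccc(O)cc1C=O | starting material
2 | 3-(hydroxymethyl)-4-methoxyphenol | COc1ccc(O)cc1CO | intermediate
3 | 3-{[(tert-butyldimethylsilyl)oxy]methyl}-4-methoxyphenol | COc1ccc(O)cc1CO[Si](C)(C)C(C)(C)C | intermediate
4 | 2-bromo-5-{[(tert-butyldimethylsilyl)oxy]methyl}-4-methoxyphenol | COc1cc(Br)c(O)cc1CO[Si](C)(C)C(C)(C)C | intermediate
5 | (2E,6E)-farnesyl bromide, (2E,6E)-1-bromo-3,7,11-trimethyldodeca-2,6,10-triene | CC(C)=CCC/C(C)=C/CC/C(C)=C/CBr | starting material
6 | lithium 5-{[(tert-butyldimethylsilyl)oxy]methyl}-2-lithio-4-methoxyphenoxide | [Li]c1cc(OC)c(CO[Si](C)(C)C(C)(C)C)cc1O[Li] | intermediate (not isolated)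
7 | 5-{[(tert-butyldimethylsilyl)oxy]methyl}-2-farnesyl-4-methoxyphenol | CC(C)=CCC/C(C)=C/CC/C(C)=C/Cc1cc(OC)c(CO[Si](C)(C)C(C)(C)C)cc1O | intermediate
8 | 5-{[(tert-butyldimethylsilyl)oxy]methyl}-2-farnesyl-4,4-dimethoxycyclohexa-2,5-dien-1-one | CC(C)=CCC/C(C)=C/CC/C(C)=C/CC1=CC(OC)(OC)C(CO[Si](C)(C)C(C)(C)C)=CC1=O | intermediate
9 | (2S,4S)-pentane-2,4-diol | C[C@H](O)C[C@H](C)O | starting material
10 | (2S,4S)-11-{[(tert-butyldimethylsilyl)oxy]methyl}-8-farnesyl-2,4-dimethyl-1,5-dioxaspiro[5.5]undeca-7,10-dien-9-one | CC(C)=CCC/C(C)=C/CC/C(C)=C/CC1=CC2(O[C@@H](C)C[C@H](C)O2)C(CO[Si](C)(C)C(C)(C)C)=CC1=O | intermediate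
11 | (1'S,2'R)-C1'–C2' epoxide of 10, oxirane oxygen on the face that is later cis to the C3' hydroxyl | CC(C)=CCC/C(C)=C/CC/C(C)=C/C[C@]12O[C@H]1C3(O[C@@H](C)C[C@H](C)O3)C(CO[Si](C)(C)C(C)(C)C)=CC2=O | intermediate
12 | (1S,6R)-1-farnesyl-4-(hydroxymethyl)-7-oxabicyclo[4.1.0]hept-3-ene-2,5-dione (farnesyl epoxyquinone) | CC(C)=CCC/C(C)=C/CC/C(C)=C/C[C@]12O[C@H]1C(=O)C(CO)=CC2=O | intermediate
13 | (1S,5S,6S)-1-farnesyl-5-hydroxy-4-(hydroxymethyl)-7-oxabicyclo[4.1.0]hept-3-en-2-one (farnesyl epoxyquinol, cyclase substrate) | CC(C)=CCC/C(C)=C/CC/C(C)=C/C[C@]12O[C@H]1[C@@H](O)C(CO)=CC2=O | intermediate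
14 | (1S,5S,6S)-5-hydroxy-4-(hydroxymethyl)-1-{[(1S,4aS,8aS)-5,5,8a-trimethyl-2-methylidenedecahydronaphthalen-1-yl]methyl}-7-oxabicyclo[4.1.0]hept-3-en-2-one | C=C1CC[C@H]2C(C)(C)CCC[C@]2(C)[C@H]1C[C@]12O[C@H]1[C@@H](O)C(CO)=CC2=O | target

Total step count: 10. Longest linear sequence: 10 steps (1 → 14).

Steps most likely to fail

Step 10. The cyclization may stall on a preparative scale: the water-insoluble substrate has to partition into a microsomal membrane, the integral membrane enzyme can lose activity outside the cell, and the allylic epoxy alcohol can degrade during a long aqueous incubation. The fallback changes the oxidation level of the cyclase substrate, the format of the biotransformation and the order of the endgame. It sets out from 12: the ketone-level compound is fed to resting cells of the cyclase-expressing Aspergillus oryzae strain (again picked for the 5S,9S,10S sense), where the enzyme stays in its native membrane, to give the drimanyl epoxyquinone F1. Luche reduction of F1 under the conditions of step 9 (same chelation by the primary hydroxyl, C6' now shielded by the decalin) comes back to the route at 14.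

Step 9. Hydride may be delivered on the epoxide face, giving the C3' epimer, or may also reach C6'. The fallback accepts the wrong face and corrects it by inversion. It sets out from 12: reduction with i-Bu2AlH (THF, −78 °C), in which aluminium bound to the primary alkoxide activates C3' and can bind the epoxide oxygen to deliver hydride on that face, should give the C3' epimer of 13 F2. Selective acetylation of the primary hydroxyl (Ac2O, 2,4,6-collidine, CH2Cl2, −40 °C) gives the monoacetate F3. A Mitsunobu reaction (4-nitrobenzoic acid, PPh3, DIAD, THF, 0 °C) inverts C3' and gives the acetate 4-nitrobenzoate diester F4. Mild methanolysis (K2CO3, MeOH, 0 °C) removes both esters and comes back to the route at 13.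

Step 7. The auxiliary may give poor facial selectivity, or a sense opposite to the chair model. The fallback replaces auxiliary control by catalyst control and drops the ketal exchange. It sets out from 8: Weitz–Scheffer epoxidation under chiral phase-transfer conditions (N-benzylcinchonidinium chloride or its cinchonine-derived pseudoenantiomer, whichever gives the (1'S,2'R) epoxide, t-BuOOH, aq. NaOH, toluene, 0 °C) gives the epoxy dimethyl ketal F5. Aqueous HF in MeCN then removes ketal and silyl group and comes back to the route at 12.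

Further compounds
F1 | step 10 | (1S,6R)-4-(hydroxymethyl)-1-{[(1S,4aS,8aS)-5,5,8a-trimethyl-2-methylidenedecahydronaphthalen-1-yl]methyl}-7-oxabicyclo[4.1.0]hept-3-ene-2,5-dione (drimanyl epoxyquinone) | C=C1CC[C@H]2C(C)(C)CCC[C@]2(C)[C@H]1C[C@]12O[C@H]1C(=O)C(CO)=CC2=O
F2 | step 9 | (1S,5R,6S)-1-farnesyl-5-hydroxy-4-(hydroxymethyl)-7-oxabicyclo[4.1.0]hept-3-en-2-one (C3' epimer of 13) | CC(C)=CCC/C(C)=C/CC/C(C)=C/C[C@]12O[C@H]1[C@H](O)C(CO)=CC2=O
F3 | step 9 | primary acetate of F2 | CC(C)=CCC/C(C)=C/CC/C(C)=C/C[C@]12O[C@H]1[C@H](O)C(COC(C)=O)=CC2=O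
F4 | step 9 | primary acetate and C3' 4-nitrobenzoate of 13 (C3' inverted relative to F3) | CC(C)=CCC/C(C)=C/CC/C(C)=C/C[C@]12O[C@H]1[C@@H](OC(=O)c3ccc(cc3)[N+](=O)[O-])C(COC(C)=O)=CC2=O
F5 | step 7 | (1'S,2'R)-C1'–C2' epoxide of 8 (epoxy dimethyl ketal) | CC(C)=CCC/C(C)=C/CC/C(C)=C/C[C@]12O[C@H]1C(OC)(OC)C(CO[Si](C)(C)C(C)(C)C)=CC2=O
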